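The two stereocentres are the tertiary benzylic carbinol carbons attached to C1 of ring A (the phenol ring that carries the CH2 bridge) and to ring B (the ring that also carries CH2OH). Each bears O, CH3, an aryl carbon and the CH2 of a 4-methylpentyl chain, so each is a 1-arylethanol carbon whose hydrogen has been exchanged for that chain. Both carbinol C–CH2 bonds are therefore made in one twofold lithiation–borylation of a bis[(R)-1-arylethyl N,N-diisopropylcarbamate], whose stereospecific 1,2-metallate shifts deliver a bis(tertiary boronic ester). The precursor is a diarylmethane assembled from two molecules of 2-hydroxy-4-methylacetophenone, phenols as benzyl ethers, CH2OH as TBS ether.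

Key step: step 14

Remarks on the chemistry:
- The target SMILES is read as the (S,S) isomer. Exchanging H for the chain changes the CIP descriptor but not the spatial arrangement, so the (R,R) bis-carbamate is the correct precursor.
- The phenols are kept as benzyl ethers because a silyl ether ortho to the benzylic carbanion would invite a 1,4 oxygen-to-carbon silyl shift.
- The TBS ether is removed only after hydrogenolysis, so that no free primary benzylic alcohol meets H2 and palladium.
- Acetic anhydride, N-bromosuccinimide, benzyl bromide, TBSCl, the carbamoyl chloride and the borate of step 13 are treated as reagents and carry no number.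
- Abbreviations: TBS = tert-butyldimethylsilyl, Cb = N,N-diisopropylcarbamoyl, Bpin = 4,4,5,5-tetramethyl-1,3,2-dioxaborolan-2-yl.

Step 1
Reactants: 1 1-(2-hydroxy-4-methylphenyl)ethanone
Product: 2 2-acetyl-5-methylphenyl acetate
Conditions: Ac2O, pyridine, DMAP (cat.), CH2Cl2, 0 °C → rt
Reagents that add atoms: acetic anhydride CC(=O)OC(C)=O
Why: O-acylation of the phenol under nucleophilic catalysis is routine, and the acetate makes the ring too electron-poor for electrophilic bromination in the next step.

Step 2
Reactants: 2 2-acetyl-5-methylphenyl acetate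
Product: 3 2-acetyl-5-(bromomethyl)phenyl acetate
Conditions: NBS (1.05 equiv), AIBN (cat.), PhCF3, 85 °C
Reagents that add atoms: N-bromosuccinimide O=C1CCC(=O)N1Br
Why: Wohl–Ziegler radical bromination should select the aryl methyl group, because the bromine atom abstracts the weak ArCH2–H bond much faster than the electron-poor C–H bonds of the acetyl and acetate methyl groups.

Step 3
Reactants: 1 1-(2-hydroxy-4-methylphenyl)ethanone
Product: 4 1-(5-bromo-2-hydroxy-4-methylphenyl)ethanone
Conditions: NBS (1.0 equiv), MeCN, 0 °C → rt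
Reagents that add atoms: N-bromosuccinimide O=C1CCC(=O)N1Br
Why: Electrophilic aromatic bromination should go para to the free phenol (C5, also ortho to CH3 and meta to acetyl), since the only other activated position, C3, is crowded between OH and CH3.

Step 4
Reactants: 4 1-(5-bromo-2-hydroxy-4-methylphenyl)ethanone
Product: 5 2-acetyl-4-bromo-5-methylphenyl acetate
Conditions: Ac2O, pyridine, DMAP (cat.), CH2Cl2, 0 °C → rt
Reagents that add atoms: acetic anhydride CC(=O)OC(C)=O
Why: O-acylation of the phenol as in step 1 protects it and deactivates the ring before the radical bromination.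

Step 5
Reactants: 5 2-acetyl-4-bromo-5-methylphenyl acetate
Product: 6 2-acetyl-4-bromo-5-(bromomethyl)phenyl acetate
Conditions: NBS (1.05 equiv), AIBN (cat.), PhCF3, 85 °C
Reagents that add atoms: N-bromosuccinimide O=C1CCC(=O)N1Br
Why: Wohl–Ziegler bromination of the only benzylic methyl group should proceed as in step 2, the ring now being fully blocked against electrophilic attack at its activated positions.

Step 6
Reactants: 6 2-acetyl-4-bromo-5-(bromomethyl)phenyl acetate
Product: 7 (5-acetoxy-4-acetyl-2-bromophenyl)methyl acetate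
Conditions: KOAc, DMF, rt
Reagents that add atoms: potassium acetate CC(=O)[O-].[K+]
Why: SN2 displacement of the benzylic bromide by acetate installs the oxygen of the future CH2OH, while the aryl bromide is inert to substitution.

Step 7
Reactants: 3 2-acetyl-5-(bromomethyl)phenyl acetate; 7 (5-acetoxy-4-acetyl-2-bromophenyl)methyl acetate
Product: 9 2-acetyl-5-{[4-acetoxy-2-(acetoxymethyl)-5-acetylphenyl]methyl}phenyl acetate, via (3-acetoxy-4-acetylbenzyl)zinc bromide 8 (not isolated)
Conditions: Zn dust, LiCl, THF, 0 °C → rt (from 3); then 7, Pd(OAc)2 (2 mol %), SPhos (4 mol %), THF, rt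
Reagents that add atoms: none
Why: Zinc inserts into the benzylic C–Br bond under conditions that tolerate ketones and esters, and the Negishi coupling then joins the benzylzinc to the aryl bromide, into whose C–Br bond zerovalent palladium inserts far faster than into any C–O bond of the acetates.

Step 8
Reactants: 9 2-acetyl-5-{[4-acetoxy-2-(acetoxymethyl)-5-acetylphenyl]methyl}phenyl acetate
Product: 10 1-[5-(4-acetyl-3-hydroxybenzyl)-2-hydroxy-4-(hydroxymethyl)phenyl]ethanone
Conditions: K2CO3 (cat.), MeOH, rt; aq. NH4Cl
Reagents that add atoms: none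
Why: Base-catalysed transesterification with methanol should remove all three acetates at once and leave the two ketones untouched.

Step 9
Reactants: 10 1-[5-(4-acetyl-3-hydroxybenzyl)-2-hydroxy-4-(hydroxymethyl)phenyl]ethanone
Product: 11 1-[5-(4-acetyl-3-(benzyloxy)benzyl)-2-(benzyloxy)-4-(hydroxymethyl)phenyl]ethanone
Conditions: BnBr, K2CO3, DMF, 50 °C
Reagents that add atoms: benzyl bromide BrCc1ccccc1
Why: Williamson ether synthesis is chemoselective here because carbonate deprotonates only the two phenols, so the primary alcohol stays free.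

Step 10
Reactants: 11 1-[5-(4-acetyl-3-(benzyloxy)benzyl)-2-(benzyloxy)-4-(hydroxymethyl)phenyl]ethanone
Product: 12 1-[5-(4-acetyl-3-(benzyloxy)benzyl)-2-(benzyloxy)-4-{[(tert-butyldimethylsilyl)oxy]methyl}phenyl]ethanone
Conditions: TBSCl, imidazole, CH2Cl2, rt
Reagents that add atoms: tert-butyldimethylsilyl chloride CC(C)(C)[Si](C)(C)Cl
Why: Silylation of the only remaining hydroxyl group is unambiguous and gives an ether that tolerates borane, NaH and s-BuLi.

Step 11
Reactants: 12 1-[5-(4-acetyl-3-(benzyloxy)benzyl)-2-(benzyloxy)-4-{[(tert-butyldimethylsilyl)oxy]methyl}phenyl]ethanone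
Product: 13 (R,R)-diol: (1R)-1-{2-(benzyloxy)-4-[(4-(benzyloxy)-5-[(1R)-1-hydroxyethyl]-2-{[(tert-butyldimethylsilyl)oxy]methyl}phenyl)methyl]phenyl}ethanol
Conditions: (S)-2-methyl-CBS-oxazaborolidine (0.2 equiv), BH3·SMe2, THF, −20 °C, slow addition of 12; MeOH quench
Reagents that add atoms: none
Why: In this Corey–Bakshi–Shibata reduction the aryl group takes the large-group position and methyl the small one in the catalyst–borane–ketone complex, so the (S)-configured oxazaborolidine should deliver hydride to the face that gives the (R)-carbinol at each of the two remote, independently reacting ketones.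

Step 12
Reactants: 13 (R,R)-diol
Product: 14 (R,R)-bis-carbamate: (1R)-1-{2-(benzyloxy)-4-[(4-(benzyloxy)-5-{(1R)-1-[(diisopropylcarbamoyl)oxy]ethyl}-2-{[(tert-butyldimethylsilyl)oxy]methyl}phenyl)methyl]phenyl}ethyl N,N-diisopropylcarbamate
Conditions: NaH, THF, 0 °C; then N,N-diisopropylcarbamoyl chloride, rt → 50 °C
Reagents that add atoms: N,N-diisopropylcarbamoyl chloride CC(C)N(C(C)C)C(Cl)=O
Why: O-carbamoylation of the sodium alkoxides forms only O–C(=O) bonds, so both carbinol configurations are retained.

Step 13
Reactants: 15 1-bromo-4-methylpentane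
Product: 17 4,4,5,5-tetramethyl-2-(4-methylpentyl)-1,3,2-dioxaborolane, via (4-methylpentyl)magnesium bromide 16 (not isolated)
Conditions: Mg, THF, reflux; then 2-isopropoxy-4,4,5,5-tetramethyl-1,3,2-dioxaborolane, −78 °C → rt; aq. NH4Cl
Reagents that add atoms: 2-isopropoxy-4,4,5,5-tetramethyl-1,3,2-dioxaborolane CC(C)OB1OC(C)(C)C(C)(C)O1
Why: Grignard formation followed by borylation with an electrophilic borate, whose ate complex loses isopropoxide on work-up, is the standard entry to primary alkyl pinacol boronic esters.

Step 14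
Reactants: 14 (R,R)-bis-carbamate; 17 4,4,5,5-tetramethyl-2-(4-methylpentyl)-1,3,2-dioxaborolane
Product: 20 bis(tertiary pinacol boronic ester) in which each benzylic carbon carries CH3 plus Bpin plus the 4-methylpentyl chain, via dilithiated bis-carbamate 18 (not isolated), via dilithium bis-boronate complex 19 (not isolated)
Conditions: s-BuLi (2.6 equiv), Et2O, −78 °C, 1 h; 17 (3.0 equiv), −78 °C, 2 h; MgBr2 in MeOH (1 M, 2.6 equiv), −78 °C → rt, 16 h
Reagents that add atoms: none
Why: s-BuLi removes each carbamate-activated benzylic hydrogen with retention, the configurationally stable lithiated carbamates 18 capture boronic ester 17 with retention to give bis-boronate 19, and in each boronate the 4-methylpentyl group shifts from boron to carbon antiperiplanar to the departing carbamate with inversion, so the chain ends up where hydrogen was and boron where the carbamate oxygen was. The closest known reaction type is the lithiation–borylation of enantioenriched secondary benzylic carbamates with pinacol boronic esters, used here at two remote and locally alike sites that react independently. No ring is closed. Each new fully substituted stereocentre is controlled only by the configuration of its own (R)-carbamate carbon, which is relayed stereospecifically to the tertiary boronic ester and, after retentive oxidation, to the (S)-alcohol. The step needs site-selective deprotonation and complete stereospecificity: coordination of the base to the carbamate carbonyl directs it to the adjacent benzylic C–H at −78 °C in Et2O ahead of the diarylmethane CH2 and the OCH2Ph hydrogens, and MgBr2 in MeOH, added before warming, speeds the 1,2-shift and protonates any lithiated carbamate released by reversal of boronate formation at these hindered ortho-benzyloxy aryl centres, so that no scrambled carbanion can re-enter.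

Step 15
Reactants: 20 bis(tertiary pinacol boronic ester)
Product: 21 (2S)-2-{2-(benzyloxy)-4-[(4-(benzyloxy)-5-[(2S)-2-hydroxy-6-methylheptan-2-yl]-2-{[(tert-butyldimethylsilyl)oxy]methyl}phenyl)methyl]phenyl}-6-methylheptan-2-ol
Conditions: H2O2 (30 % aq.), NaOH (2 M aq.), THF, 0 °C → rt
Reagents that add atoms: hydrogen peroxide OO
Why: Oxidation of each C–B bond by hydroperoxide proceeds by a 1,2-shift of carbon from boron to oxygen with retention, so oxygen takes the place of boron at both centres, and benzyl and silyl ethers are stable to the alkaline medium.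

Step 16
Reactants: 21 bis(benzyl ether) diol
Product: 22 (2S)-2-{4-[(2-{[(tert-butyldimethylsilyl)oxy]methyl}-4-hydroxy-5-[(2S)-2-hydroxy-6-methylheptan-2-yl]phenyl)methyl]-2-hydroxyphenyl}-6-methylheptan-2-ol
Conditions: H2 (1 atm), Pd/C, EtOAc, rt
Reagents that add atoms: none
Why: Hydrogenolysis of aryl benzyl ethers in a neutral aprotic solvent should be much faster than cleavage of the tertiary benzylic C–OH bonds or of the silyl-protected primary benzylic C–O bond, and it does not touch the stereocentres.

Step 17
Reactants: 22 bisphenol TBS ether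
Product: 23 disydonol C
Conditions: Bu4NF, THF, 0 °C → rt; aq. NH4Cl
Reagents that add atoms: none
Why: Fluoride-driven desilylation, powered by the strong Si–F bond, frees the primary alcohol under non-acidic conditions that spare the acid-sensitive tertiary benzylic alcohols.

Compound list
1 | 1-(2-hydroxy-4-methylphenyl)ethanone | CC(=O)c1ccc(C)cc1O | starting material
2 | 2-acetyl-5-methylphenyl acetate | CC(=O)Oc1cc(C)ccc1C(C)=O | intermediate
3 | 2-acetyl-5-(bromomethyl)phenyl acetate | CC(=O)Oc1cc(CBr)ccc1C(C)=O | intermediate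
4 | 1-(5-bromo-2-hydroxy-4-methylphenyl)ethanone | CC(=O)c1cc(Br)c(C)cc1O | intermediate
5 | 2-acetyl-4-bromo-5-methylphenyl acetate | CC(=O)Oc1cc(C)c(Br)cc1C(C)=O | intermediate
6 | 2-acetyl-4-bromo-5-(bromomethyl)phenyl acetate | CC(=O)Oc1cc(CBr)c(Br)cc1C(C)=O | intermediate
7 | (5-acetoxy-4-acetyl-2-bromophenyl)methyl acetate | CC(=O)OCc1cc(OC(C)=O)c(C(C)=O)cc1Br | intermediate
8 | (3-acetoxy-4-acetylbenzyl)zinc bromide | CC(=O)Oc1cc(C[Zn]Br)ccc1C(C)=O | intermediate (not isolated)
9 | 2-acetyl-5-{[4-acetoxy-2-(acetoxymethyl)-5-acetylphenyl]methyl}phenyl acetate | CC(=O)Oc1cc(Cc2cc(C(C)=O)c(OC(C)=O)cc2COC(C)=O)ccc1C(C)=O | intermediate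
10 | 1-[5-(4-acetyl-3-hydroxybenzyl)-2-hydroxy-4-(hydroxymethyl)phenyl]ethanone | CC(=O)c1ccc(Cc2cc(C(C)=O)c(O)cc2CO)cc1O | intermediate
11 | 1-[5-(4-acetyl-3-(benzyloxy)benzyl)-2-(benzyloxy)-4-(hydroxymethyl)phenyl]ethanone | CC(=O)c1ccc(Cc2cc(C(C)=O)c(OCc3ccccc3)cc2CO)cc1OCc1ccccc1 | intermediate
12 | 1-[5-(4-acetyl-3-(benzyloxy)benzyl)-2-(benzyloxy)-4-{[(tert-butyldimethylsilyl)oxy]methyl}phenyl]ethanone | CC(=O)c1ccc(Cc2cc(C(C)=O)c(OCc3ccccc3)cc2CO[Si](C)(C)C(C)(C)C)cc1OCc1ccccc1 | intermediate
13 | (1R)-1-{2-(benzyloxy)-4-[(4-(benzyloxy)-5-[(1R)-1-hydroxyethyl]-2-{[(tert-butyldimethylsilyl)oxy]methyl}phenyl)methyl]phenyl}ethanol | C[C@@H](O)c1ccc(Cc2cc([C@@H](C)O)c(OCc3ccccc3)cc2CO[Si](C)(C)C(C)(C)C)cc1OCc1ccccc1 | intermediate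
14 | (1R)-1-{2-(benzyloxy)-4-[(4-(benzyloxy)-5-{(1R)-1-[(diisopropylcarbamoyl)oxy]ethyl}-2-{[(tert-butyldimethylsilyl)oxy]methyl}phenyl)methyl]phenyl}ethyl N,N-diisopropylcarbamate | C[C@@H](OC(=O)N(C(C)C)C(C)C)c1ccc(Cc2cc([C@@H](C)OC(=O)N(C(C)C)C(C)C)c(OCc3ccccc3)cc2CO[Si](C)(C)C(C)(C)C)cc1OCc1ccccc1 | intermediate
15 | 1-bromo-4-methylpentane | CC(C)CCCBr | starting material
16 | (4-methylpentyl)magnesium bromide | CC(C)CCC[Mg]Br | intermediate (not isolated)
17 | 4,4,5,5-tetramethyl-2-(4-methylpentyl)-1,3,2-dioxaborolane | CC(C)CCCB1OC(C)(C)C(C)(C)O1 | intermediate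
18 | dilithiated bis-carbamate (14 with Li in place of each carbamate-bearing benzylic H, configuration retained) | C[C@@]([Li])(OC(=O)N(C(C)C)C(C)C)c1ccc(Cc2cc([C@@]([Li])(C)OC(=O)N(C(C)C)C(C)C)c(OCc3ccccc3)cc2CO[Si](C)(C)C(C)(C)C)cc1OCc1ccccc1 | intermediate (not isolated)
19 | dilithium bis-boronate complex (each carbamate-bearing carbon of 14 bonded to the tetracoordinate boron of one molecule of 17, carbamates still in place) | C[C@@]([B-]1(CCCC(C)C)OC(C)(C)C(C)(C)O1)(OC(=O)N(C(C)C)C(C)C)c1ccc(Cc2cc([C@@]([B-]4(CCCC(C)C)OC(C)(C)C(C)(C)O4)(C)OC(=O)N(C(C)C)C(C)C)c(OCc3ccccc3)cc2CO[Si](C)(C)C(C)(C)C)cc1OCc1ccccc1.[Li+].[Li+] | intermediate (not isolated)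
20 | bis(tertiary pinacol boronic ester): the diarylmethane of 14 with each CH(OCb)CH3 carbon now C(CH3)(Bpin)(4-methylpentyl), both centres R by CIP because boron ranks lowest | CC(C)CCC[C@](C)(B1OC(C)(C)C(C)(C)O1)c1ccc(Cc2cc([C@@](C)(B3OC(C)(C)C(C)(C)O3)CCCC(C)C)c(OCc3ccccc3)cc2CO[Si](C)(C)C(C)(C)C)cc1OCc1ccccc1 | intermediate
21 | (2S)-2-{2-(benzyloxy)-4-[(4-(benzyloxy)-5-[(2S)-2-hydroxy-6-methylheptan-2-yl]-2-{[(tert-butyldimethylsilyl)oxy]methyl}phenyl)methyl]phenyl}-6-methylheptan-2-ol | CC(C)CCC[C@](C)(O)c1ccc(Cc2cc([C@@](C)(O)CCCC(C)C)c(OCc3ccccc3)cc2CO[Si](C)(C)C(C)(C)C)cc1OCc1ccccc1 | intermediate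
22 | (2S)-2-{4-[(2-{[(tert-butyldimethylsilyl)oxy]methyl}-4-hydroxy-5-[(2S)-2-hydroxy-6-methylheptan-2-yl]phenyl)methyl]-2-hydroxyphenyl}-6-methylheptan-2-ol | CC(C)CCC[C@](C)(O)c1ccc(Cc2cc([C@@](C)(O)CCCC(C)C)c(O)cc2CO[Si](C)(C)C(C)(C)C)cc1O | intermediate
23 | disydonol C, (2S)-2-{2-hydroxy-4-[(4-hydroxy-2-(hydroxymethyl)-5-[(2S)-2-hydroxy-6-methylheptan-2-yl]phenyl)methyl]phenyl}-6-methylheptan-2-ol | CC(C)CCC[C@](C)(O)c1ccc(Cc2cc([C@@](C)(O)CCCC(C)C)c(O)cc2CO)cc1O | target

Total step count: 17 steps.
Longest linear sequence: 14 steps (steps 3 to 12 and 14 to 17, from 1 through ring B to 23).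

Steps most likely to fail

Step 14. The boronate may revert to lithiated carbamate and boronic ester before the 1,2-shift, which would erode stereochemical fidelity at one or both centres, and the double conversion may stop halfway. The fallback moves to the trialkylborane manifold, where ate-complex formation is irreversible and migration is fast. Borylation there occurs with inversion, so the enantiomeric carbamates are needed. It sets out from diketone 12. Reduction as in step 11 but with (R)-2-methyl-CBS-oxazaborolidine should give the (S,S)-diol F1, and carbamoylation as in step 12 the (S,S)-bis-carbamate F2. Lithiation with s-BuLi in Et2O at −78 °C and addition of tris(4-methylpentyl)borane F3 (from three equivalents of Grignard reagent 16 and BF3·OEt2) should give, on warming, the bis(tertiary dialkylborane) F4. This is oxidised in the same flask with NaOH and H2O2, and the fallback comes back to the route at 21.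

Step 11. Facial selectivity may be incomplete at one or both carbonyl groups, and because the two centres are remote the resulting stereoisomers would not separate by ordinary means. The fallback replaces asymmetric induction by an enzymatic sorting that turns stereoisomers into constitutionally different compounds. It sets out from 12. NaBH4 in MeOH gives the diol as a mixture of all stereoisomers F5. Immobilised Candida antarctica lipase B with vinyl acetate in toluene at 40 °C acylates only (R)-configured carbinols, so only the (R,R)-isomer should become the (R,R)-diacetate F6, which is separated by chromatography from mono-acetates and untouched diol. K2CO3 in MeOH then brings the fallback back to the route at 13. The other isomers can be deacetylated, oxidised to 12 with MnO2 and recycled, and the same acylation and separation can polish material from the reduction of step 11.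

Step 7. Reductive homocoupling of the benzylic bromide during zinc insertion, or slow coupling at the ortho-substituted aryl bromide, may lower the efficiency of the union. The fallback reverses the roles so that the benzylic bromide serves as electrophile and no organozinc is needed. It sets out from 7. Miyaura borylation (B2pin2, PdCl2(dppf), KOAc, dioxane, 80 °C) gives the aryl pinacol boronic ester F7. Suzuki–Miyaura coupling of this with benzylic bromide 3 (Pd(PPh3)4, CsF, 1,2-dimethoxyethane, 80 °C) comes back to the route at 9.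

Further compounds
F1 | step 14 | (1S)-1-{2-(benzyloxy)-4-[(4-(benzyloxy)-5-[(1S)-1-hydroxyethyl]-2-{[(tert-butyldimethylsilyl)oxy]methyl}phenyl)methyl]phenyl}ethanol | C[C@H](O)c1ccc(Cc2cc([C@H](C)O)c(OCc3ccccc3)cc2CO[Si](C)(C)C(C)(C)C)cc1OCc1ccccc1
F2 | step 14 | (S,S)-bis(N,N-diisopropylcarbamate) of F1 | C[C@H](OC(=O)N(C(C)C)C(C)C)c1ccc(Cc2cc([C@H](C)OC(=O)N(C(C)C)C(C)C)c(OCc3ccccc3)cc2CO[Si](C)(C)C(C)(C)C)cc1OCc1ccccc1
F3 | step 14 | tris(4-methylpentyl)borane | CC(C)CCCB(CCCC(C)C)CCCC(C)C
F4 | step 14 | bis(tertiary dialkylborane): as 20 but with bis(4-methylpentyl)boryl in place of each Bpin | CC(C)CCC[C@](C)(B(CCCC(C)C)CCCC(C)C)c1ccc(Cc2cc([C@@](C)(B(CCCC(C)C)CCCC(C)C)CCCC(C)C)c(OCc3ccccc3)cc2CO[Si](C)(C)C(C)(C)C)cc1OCc1ccccc1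
F5 | step 11 | diol of constitution 13 as a mixture of all stereoisomers | CC(O)c1ccc(Cc2cc(C(C)O)c(OCc3ccccc3)cc2CO[Si](C)(C)C(C)(C)C)cc1OCc1ccccc1
F6 | step 11 | (R,R)-diacetate of 13 | C[C@@H](OC(C)=O)c1ccc(Cc2cc([C@@H](C)OC(C)=O)c(OCc3ccccc3)cc2CO[Si](C)(C)C(C)(C)C)cc1OCc1ccccc1
F7 | step 7 | [5-acetoxy-4-acetyl-2-(4,4,5,5-tetramethyl-1,3,2-dioxaborolan-2-yl)phenyl]methyl acetate | CC(=O)OCc1cc(OC(C)=O)c(C(C)=O)cc1B1OC(C)(C)C(C)(C)O1
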